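# Synthesis plan for CNP0174688.1: ring C of unit M by ortho-quinone methide annulation

Compound numbers 1–28 are those of the steps and the compound list below. Unit T is the 4',7,8-trihydroxyflavan-3,4-diol (teracacidin) unit. Unit M is the 3',4',7,8-tetrahydroxyflavan-3-ol unit, joined through its C4 to C6 of unit T.

## The problem

The target joins two flavan units by one C–C bond, so C4 of unit M is a doubly benzylic methine between two electron-rich arenes. Each unit has three contiguous stereocentres: unit T is all-cis (2R,3R,4R), and unit M is 2,3-cis-3,4-trans (2R,3R,4S). Within one pyran ring the centres can steer each other, since an acyloxy group at C3 can direct a hydride at C2 and the C4 substituent biases C3. The two triads are separated by the flat ring A of unit T, so their relation must come from an enantiopure unit T and reagent control at C4 of unit M. Both 2,3-cis relations are the less stable ones and have to be set kinetically by hydride delivery. The benzylic C4 hydroxyl of unit T (para to O7, ortho to O1) ionises easily, the interflavan bond is acid-labile, and the seven phenols oxidise in air. The phenols are therefore masked to the end and the diol of unit T is carried in a form that resists ionisation. The enabling feature is that C4 of unit M is benzylic to ring A of unit M, whose ortho carbon C8a bears O1. C4, C4a, C8a and O1 thus form a latent ortho-quinone methide that lacks only C2–C3, which an enol ether of an aryl ketone carrying the C3 oxygen can supply.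

## Retrosynthesis

**Protecting groups (28 from 27 from 26).** The seven O-benzyl bonds of 27 are cut last by neutral hydrogenolysis. Before that, the benzoate at O3 of unit M and the cyclic carbonate of unit T in 26 are removed by methanolysis. This order is chosen because a benzylic carbonate is hydrogenolysed at C4 faster than a free hydroxyl.

**C2–H of unit M (26 from 25).** Cutting C2–H leads to the hemiketal 25, the direct product of the annulation. Against a cut at O1–C2 (Mitsunobu closure) this needs no open-chain diol. The C3 benzoate of 25 is placed to direct hydride to the face anti to itself. The forward step must ionise the tertiary hemiketal without ionising C4 of unit T.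

**C3–C4 and O1–C2 of unit M (25 from 18 and 22).** This is the key cut. The neighbouring cut at C4(M)–C6(T), the cation arylation, would need a complete 2,3-cis unit M with a leaving group at C4 beforehand. The chosen cut closes ring C, brings in the C3 oxygen and the ring B aryl group, and attaches unit T in one operation. The precursors are the 2-hydroxybenzhydrol 18 and the two-carbon enol ether 22. The forward reaction must control the face of C4 by a chiral acid and give the 3,4-trans relation.

**Carbinol carbon to C6 of unit T (18 from 15 and 2).** The benzhydrol is cut into the aryl iodide 15 (as Grignard reagent 16) and the salicylaldehyde 2 (as phenoxide 17). The reverse polarity would need an ortho-metalated protected phenol and an extra deprotection next to an acid-labile carbinol. The carbinol configuration is irrelevant.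

**Enol ether (22 from 21 from 20 from 19).** The O–Si bond, the two benzyl ethers and the C–O bond of the benzoate are cut back to the chloro ketone 19.

**C6–I and the carbonate (15 from 14 from 13).** Iodination is placed after the diol 13 is tied up as carbonate 14. Ring A of unit T is then the only strongly activated arene, and C6 is its most nucleophilic position.

**C4–O of unit T (13 from 12, 11, 10, 9 and 8).** The C4 oxygen is introduced by benzylic oxidation of the silyl ether 9 to alcohol 10. Its configuration is then set through ketone 11 and hydride delivery anti to the axial C3 silyloxy group, giving 12. Hydrogenation of a flavonol would give the same all-cis array but as a racemate, and it does not tolerate benzyl ethers. Dihydroxylation of a flav-3-ene places both oxygens trans to the aryl group.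

**C3–O of unit T (8 from 7 from 5).** The 2,3-cis alcohol 8 comes from ketone 7 by bulky hydride. Ketone 7 comes from the enal 5 by Baeyer–Villiger excision of the formyl carbon through the enol formate 6.

**O1–C2 and C3–C4 of unit T (5 from 2 and 4; 4 from 3; 2 from 1).** The chromene 5 is cut into salicylaldehyde 2 and enal 4. An amine-catalysed oxa-Michael/aldol condensation sets C2, the only stereocentre that needs an external source of chirality in unit T. Aldehyde 2 is used twice, as ring A of unit T and as ring A of unit M.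

## Roads not taken

**Alternative 1:** C4 of unit M is made first, without either heterocycle, by cutting C3–C4 and C4–C4a. An aryl acetylide adds to an aldehyde. In the same flask a chiral phosphoric acid ionises the propargylic carbinol to a para-quinone methide, which a phenol captures through its ortho carbon to give the diarylpropyne A1.
- Merits: three components meet in one flask, and asymmetric 1,6-additions of phenols to para-quinone methides are better precedented than the enol ether addition used here.
- Weak points: A1 holds one of six stereocentres and neither ring C. The alkyne still needs regioselective hydration, oxygenation at C3 anti to C4 and a stereocontrolled ring closure. All of unit T must then be grown on a phenol that already carries unit M. Alkynyl para-quinone methides can also react at the remote alkyne carbon to give allenes.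
- Comparison: it is shorter and safer up to its key step. The chosen plan sets against this a key step that forms two bonds, ring C and both C3 and C4 with the C3 oxygen in place, and a unit T that arrives complete, so only three steps follow.

**Alternative 2:** Both rings C are closed last by cutting O1–C8a in each unit. A palladium catalyst with a bulky biaryl phosphine and a carbonate base couples each benzylic C2 hydroxyl with its own aryl bromide, with retention, to give A2.
- Merits: the C2 centres are ordinary carbinols set in the open chain, and no acid or hemiketal reduction is involved.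
- Weak points: the open-chain precursor must already hold all six stereocentres, including the doubly benzylic C4 of unit M, for which this road has no solution of its own. Secondary benzylic alkoxides on palladium undergo β-hydride elimination to aryl ketones. The aryl bromides are electron-rich and flanked by benzyloxy groups. Two such closures must succeed in one heavy molecule.
- Comparison: for C2 this road is better, since retention at a preformed carbinol is more secure than a directed hydride addition. The chosen plan sets against this a ring closure by ketalisation and a built-in answer to C4.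

**Alternative 3:** Ring C of unit M is reached by ring expansion. A buffered peracid converts a 3-arylindanone into the 4-aryl-3,4-dihydrocoumarin A3 by aryl migration, leaving C4 untouched.
- Merits: the C4 centre can be set in the indanone by well-precedented asymmetric conjugate arylation, the migration is stereoretentive, and the lactone is robust.
- Weak points: a peracid meets several very electron-rich arenes. After A3 the route still needs C3 hydroxylation, addition of the ring B aryl metal to the lactone and the same hemiketal reduction as here. The aryl group of A3 is only ring A of unit T, so its pyran ring with three stereocentres must be built afterwards in linear fashion.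
- Comparison: it is better in the precedent for C4 and in the stability of its intermediates. The chosen plan sets against this that it reaches the hemiketal in one step with the C2 aryl group, the C3 oxygen and a finished unit T.

Key step: step 17

Assumption: the sense of induction of the phosphoric acid at C4 of unit M in step 17 cannot be derived with certainty for this ion pair; the acid is defined as the enantiomer that gives the configuration drawn for 25.

## Route

Step 1
Reactants: 1 2,3,4-trihydroxybenzaldehyde
Product: 2 3,4-bis(benzyloxy)-2-hydroxybenzaldehyde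
Conditions: BnBr (2.1 equiv), K2CO3 (2.1 equiv), DMF, 0 °C to rt
Reagents that add atoms: benzyl bromide, BrCc1ccccc1
Why: Williamson etherification; the 2-hydroxyl is held in a hydrogen bond to the formyl group and is the least nucleophilic, so two equivalents of halide should alkylate O4 and O3 only.

Step 2
Reactants: 3 4-(benzyloxy)benzaldehyde
Product: 4 (E)-3-[4-(benzyloxy)phenyl]prop-2-enal
Conditions: Ph3P=CHCHO, toluene, 80 °C
Reagents that add atoms: (triphenylphosphoranylidene)acetaldehyde, O=CC=P(c1ccccc1)(c1ccccc1)c1ccccc1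
Why: Wittig olefination with a stabilised ylide, which gives the (E)-enal; the product enal is a poorer electrophile than 3, which limits a second homologation.

Step 3
Reactants: 2 3,4-bis(benzyloxy)-2-hydroxybenzaldehyde, 4 (E)-3-[4-(benzyloxy)phenyl]prop-2-enal
Product: 5 (2R)-7,8-bis(benzyloxy)-2-[4-(benzyloxy)phenyl]-2H-chromene-3-carbaldehyde
Conditions: (S)-2-[diphenyl(trimethylsilyloxy)methyl]pyrrolidine (20 mol%), 2-nitrobenzoic acid (20 mol%), 4 Å MS, toluene, rt
Reagents that add atoms: none
Why: Amine-catalysed domino oxa-Michael/aldol condensation of a salicylaldehyde with an enal (iminium, then enamine activation), a known route to 2-aryl-2H-chromene-3-carbaldehydes. The phenol should add to the β-carbon of the (E)-iminium ion on the face away from the diphenyl(silyloxy)methyl group, which gives 2R.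

Step 4
Reactants: 5 (2R)-7,8-bis(benzyloxy)-2-[4-(benzyloxy)phenyl]-2H-chromene-3-carbaldehyde
Product: 7 (2R)-7,8-bis(benzyloxy)-2-[4-(benzyloxy)phenyl]chroman-3-one, via 2H-chromen-3-yl formate 6 (not isolated)
Conditions: m-CPBA (1.1 equiv), NaHCO3, CH2Cl2, 0 °C; then MeOH, Et3N (cat.), 0 °C
Reagents that add atoms: m-chloroperbenzoic acid, OOC(=O)c1cccc(Cl)c1
Why: Baeyer–Villiger oxidation of an α,β-unsaturated aldehyde (vinyl migration) gives the enol formate, and its methanolysis releases the ketone. C2 is not touched; cold, weakly basic conditions are used because C2–H is now α to a carbonyl.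

Step 5
Reactants: 7 (2R)-7,8-bis(benzyloxy)-2-[4-(benzyloxy)phenyl]chroman-3-one
Product: 8 (2R,3R)-7,8-bis(benzyloxy)-2-[4-(benzyloxy)phenyl]chroman-3-ol
Conditions: LiBH(s-Bu)3, THF, −78 °C; aq. NH4Cl
Reagents that add atoms: none
Why: Bulky-hydride reduction of a flavan-3-one; attack anti to the equatorial C2 aryl group gives the axial alcohol, the 2,3-cis (3R) isomer, as known for turning 2,3-trans into 2,3-cis flavan-3-ol ethers. Recrystallisation of 8 should raise the enantiomeric purity.

Step 6
Reactants: 8 (2R,3R)-7,8-bis(benzyloxy)-2-[4-(benzyloxy)phenyl]chroman-3-ol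
Product: 9 (2R,3R)-7,8-bis(benzyloxy)-2-[4-(benzyloxy)phenyl]-3-[(tert-butyldimethylsilyl)oxy]chroman
Conditions: t-BuMe2SiOTf, 2,6-lutidine, CH2Cl2, 0 °C
Reagents that add atoms: tert-butyldimethylsilyl trifluoromethanesulfonate, CC(C)(C)[Si](C)(C)OS(=O)(=O)C(F)(F)F
Why: Silylation of the hindered axial alcohol; a non-participating, base-stable group is wanted at O3 for the oxidation at C4 and the ketone reduction.

Step 7
Reactants: 9 (2R,3R)-7,8-bis(benzyloxy)-2-[4-(benzyloxy)phenyl]-3-[(tert-butyldimethylsilyl)oxy]chroman
Product: 10 (2R,3R)-7,8-bis(benzyloxy)-2-[4-(benzyloxy)phenyl]-3-[(tert-butyldimethylsilyl)oxy]chroman-4-ol (C4 epimers)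
Conditions: DDQ (1.5 equiv), CH2Cl2/H2O (20:1), rt
Reagents that add atoms: water, O
Why: DDQ-mediated benzylic C–H oxidation of an O-alkylated flavan-3-ol (hydride abstraction at C4, para to O7 and ortho to O1, then capture by water), known for flavan-3-ol ethers with resorcinol- and phloroglucinol-type rings A. The C4 configuration is erased in step 8.

Step 8
Reactants: 10 (2R,3R)-7,8-bis(benzyloxy)-2-[4-(benzyloxy)phenyl]-3-[(tert-butyldimethylsilyl)oxy]chroman-4-ol
Product: 11 (2R,3S)-7,8-bis(benzyloxy)-2-[4-(benzyloxy)phenyl]-3-[(tert-butyldimethylsilyl)oxy]chroman-4-one (2,3-cis)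
Conditions: Dess–Martin periodinane, NaHCO3, CH2Cl2, rt
Reagents that add atoms: none
Why: Dess–Martin oxidation of the benzylic alcohol; the buffered neutral medium avoids epimerisation of the 2,3-cis α-silyloxy ketone.

Step 9
Reactants: 11 (2R,3S)-7,8-bis(benzyloxy)-2-[4-(benzyloxy)phenyl]-3-[(tert-butyldimethylsilyl)oxy]chroman-4-one
Product: 12 (2R,3R,4R)-7,8-bis(benzyloxy)-2-[4-(benzyloxy)phenyl]-3-[(tert-butyldimethylsilyl)oxy]chroman-4-ol
Conditions: NaBH4, THF/MeOH, −20 °C
Reagents that add atoms: none
Why: Ketone reduction; in the 2,3-cis series the C3 silyloxy group is axial and shields its face, so hydride enters anti to it and the new hydroxyl is cis to O3 and to the C2 aryl group (4R). Carbon nucleophiles are known to add to such 4-oxo-2,3-cis-flavans in the same sense.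

Step 10
Reactants: 12 (2R,3R,4R)-7,8-bis(benzyloxy)-2-[4-(benzyloxy)phenyl]-3-[(tert-butyldimethylsilyl)oxy]chroman-4-ol
Product: 13 (2R,3R,4R)-7,8-bis(benzyloxy)-2-[4-(benzyloxy)phenyl]chroman-3,4-diol (tri-O-benzylteracacidin)
Conditions: Bu4NF, AcOH, THF, 0 °C to rt
Reagents that add atoms: none
Why: Fluoride-mediated desilylation; buffering with acetic acid keeps the medium from ionising or epimerising the benzylic carbinol.

Step 11
Reactants: 13 (2R,3R,4R)-7,8-bis(benzyloxy)-2-[4-(benzyloxy)phenyl]chroman-3,4-diol
Product: 14 tri-O-benzylteracacidin 3,4-carbonate (cis-fused cyclic carbonate of 13)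
Conditions: 1,1'-carbonyldiimidazole, 4-(dimethylamino)pyridine (cat.), THF, 50 °C
Reagents that add atoms: 1,1'-carbonyldiimidazole, O=C(n1ccnc1)n1ccnc1
Why: Cyclic carbonate formation from a cis-1,2-diol. The electron-poor, cis-fused ring disfavours ionisation at C4 and, should ionisation occur, can only close again on the same face.

Step 12
Reactants: 14 tri-O-benzylteracacidin 3,4-carbonate
Product: 15 6-iodo-tri-O-benzylteracacidin 3,4-carbonate
Conditions: NIS, CF3CO2H (cat.), MeCN, 0 °C
Reagents that add atoms: N-iodosuccinimide, O=C1CCC(=O)N1I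
Why: Electrophilic aromatic iodination; C6 is para to O1 and ortho to O7, whereas C5 is para only to the twisted O8 and peri to C4, so substitution should occur at C6.

Step 13
Reactants: 15 6-iodo-tri-O-benzylteracacidin 3,4-carbonate, 2 3,4-bis(benzyloxy)-2-hydroxybenzaldehyde
Product: 18 6-{[3,4-bis(benzyloxy)-2-hydroxyphenyl](hydroxy)methyl}-tri-O-benzylteracacidin 3,4-carbonate (carbinol epimers), via arylmagnesium chloride 16 (not isolated), via sodium phenoxide 17 (not isolated)
Conditions: 15, i-PrMgCl·LiCl, THF, −20 °C; 2, NaH, THF, 0 °C; combine, −20 to 0 °C; pH 7 phosphate buffer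
Reagents that add atoms: none
Why: Iodine–magnesium exchange followed by Grignard addition to the aldehyde. The exchange should outrun attack on the cyclic carbonate at −20 °C, the phenoxide keeps the acidic hydroxyl from protonating 16, and magnesium held between the phenoxide and formyl oxygens activates the carbonyl. The carbinol centre is not controlled and need not be, since it is lost in step 17.

Step 14
Reactants: 19 2-chloro-1-(3,4-dihydroxyphenyl)ethanone
Product: 20 2-(3,4-dihydroxyphenyl)-2-oxoethyl benzoate
Conditions: PhCO2Na, NaI (cat.), DMF, 50 °C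
Reagents that add atoms: sodium benzoate, [Na+].[O-]C(=O)c1ccccc1
Why: SN2 displacement of an α-chloro ketone by a carboxylate; benzoate is too weak a base to deprotonate the catechol, so O-alkylation of the phenols should not compete.

Step 15
Reactants: 20 2-(3,4-dihydroxyphenyl)-2-oxoethyl benzoate
Product: 21 2-[3,4-bis(benzyloxy)phenyl]-2-oxoethyl benzoate
Conditions: BnBr, K2CO3, acetone, reflux
Reagents that add atoms: benzyl bromide, BrCc1ccccc1
Why: Williamson etherification of the catechol under anhydrous conditions that leave the benzoate in place.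

Step 16
Reactants: 21 2-[3,4-bis(benzyloxy)phenyl]-2-oxoethyl benzoate
Product: 22 (Z)-2-[3,4-bis(benzyloxy)phenyl]-2-(trimethylsilyloxy)ethenyl benzoate
Conditions: Me3SiOTf, Et3N, CH2Cl2, 0 °C
Reagents that add atoms: trimethylsilyl trifluoromethanesulfonate, C[Si](C)(C)OS(=O)(=O)C(F)(F)F
Why: Soft enolisation and O-silylation of an aryl ketone with a single α-position. The (Z)-isomer, with the benzoyloxy group trans to the aryl group, is favoured by allylic strain, as for enol silanes of propiophenones.

Step 17
Reactants: 18 6-{[3,4-bis(benzyloxy)-2-hydroxyphenyl](hydroxy)methyl}-tri-O-benzylteracacidin 3,4-carbonate, 22 (Z)-2-[3,4-bis(benzyloxy)phenyl]-2-(trimethylsilyloxy)ethenyl benzoate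
Product: 25 6-{(3,4-trans)-3-(benzoyloxy)-7,8-bis(benzyloxy)-2-[3,4-bis(benzyloxy)phenyl]-2-hydroxychroman-4-yl}-tri-O-benzylteracacidin 3,4-carbonate (C2 anomers), via ortho-quinone methide 23 (not isolated), via 2-O-trimethylsilyl ketal 24 (not isolated)
Conditions: 3,3'-bis(2,4,6-triisopropylphenyl)-1,1'-binaphthyl-2,2'-diyl hydrogen phosphate (10 mol%, the enantiomer that delivers 25), 4 Å MS, toluene, −40 to −20 °C; then AcOH, THF/H2O, 0 °C
Reagents that add atoms: none
Why: Proposed new method: the phosphoric acid ionises the doubly benzylic carbinol of 18 to the (E)-ortho-quinone methide 23, which stays hydrogen-bonded and ion-paired to the chiral phosphate; enol ether 22 attacks the methide carbon (C4) through its benzoyloxy-bearing carbon (C3) in a Mukaiyama–Michael addition, and the phenol oxygen then adds to the silyloxycarbenium ion at C2 to give ketal 24, which is hydrolysed to 25 on work-up. The closest known reactions are the binaphthyl phosphoric acid-catalysed additions of enamides, enols of 1,3-dicarbonyl compounds and vinyl sulfides to ortho-quinone methides generated in this way from 2-hydroxybenzhydrols, and the Lewis-acid additions of silyl enol ethers to benzhydryl cations; an acyloxy-substituted silyl enol ether has not been used. Ring C of unit M closes by 6-exo-trig addition of O1 to the C2 oxocarbenium ion, overall a formal inverse-demand hetero-[4+2] annulation. C4 is set by the catalyst, whose phosphate blocks one face of the planar methide; the stereocentres of unit T are too remote to help, so this is reagent control. C3 is set relative to C4 in the C–C bond formation, where the (Z)-enol ether should turn its hydrogen and not its benzoyloxy group toward the arene of unit T (open transition state, 3,4-trans); because C3 is α to the ketone of the ring-opened tautomer, a trace of amine can equilibrate it to the trans isomer. C2 is left as a mixture of anomers and is settled in step 18. The step needs ionisation of the benzhydrol in preference to the benzylic carbonate of unit T, which the far greater stability of the bis(alkoxyaryl)methyl cation and the electron-poor carbonate should secure. It also needs C-attack of 22 before its protodesilylation, which the sieves and the low temperature favour.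

Step 18
Reactants: 25 6-{(3,4-trans)-3-(benzoyloxy)-7,8-bis(benzyloxy)-2-[3,4-bis(benzyloxy)phenyl]-2-hydroxychroman-4-yl}-tri-O-benzylteracacidin 3,4-carbonate
Product: 26 6-{(2,3-cis-3,4-trans)-3-(benzoyloxy)-7,8-bis(benzyloxy)-2-[3,4-bis(benzyloxy)phenyl]chroman-4-yl}-tri-O-benzylteracacidin 3,4-carbonate
Conditions: Et3SiH (3 equiv), Me3SiOTf (0.2 equiv), CH2Cl2, −78 to −40 °C
Reagents that add atoms: none
Why: Ionic reduction of a hemiketal (reductive etherification). The C3 benzoate bridges the C2 oxocarbenium ion as a dioxolanylium ion on its own face, so hydride enters anti to it and the C2 aryl group ends cis to O3, as in reductive etherifications that give 2,3-cis-flavan-3-ol esters. The tertiary hemiketal ionises at −78 °C, well below what the carbonate of unit T should need.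

Step 19
Reactants: 26 6-{(2,3-cis-3,4-trans)-3-(benzoyloxy)-7,8-bis(benzyloxy)-2-[3,4-bis(benzyloxy)phenyl]chroman-4-yl}-tri-O-benzylteracacidin 3,4-carbonate
Product: 27 hepta-O-benzyl ether of the target (all seven phenols benzylated; O3 of unit M and O3, O4 of unit T free)
Conditions: K2CO3, MeOH/THF, rt
Reagents that add atoms: none
Why: Transesterification removes the benzoate and the cyclic carbonate in one operation. It precedes hydrogenolysis because a benzylic carbonate would be cleaved reductively at C4.

Step 20
Reactants: 27 hepta-O-benzyl ether of the target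
Product: 28 CNP0174688.1: (2R,3R,4R)-teracacidin carrying at C6 the (2R,3R,4S)-3-hydroxy-7,8-dihydroxy-2-(3,4-dihydroxyphenyl)chroman-4-yl group
Conditions: H2 (1 atm), Pd(OH)2/C, THF/MeOH, rt
Reagents that add atoms: none
Why: Hydrogenolysis of the seven aryl benzyl ethers under neutral conditions; no stereocentre is touched.

## Compound list

1 | 2,3,4-trihydroxybenzaldehyde | O=Cc1ccc(O)c(O)c1O | starting material
2 | 3,4-bis(benzyloxy)-2-hydroxybenzaldehyde | O=Cc1ccc(OCc2ccccc2)c(OCc2ccccc2)c1O | intermediate
3 | 4-(benzyloxy)benzaldehyde | O=Cc1ccc(OCc2ccccc2)cc1 | starting material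
4 | (E)-3-[4-(benzyloxy)phenyl]prop-2-enal | O=C/C=C/c1ccc(OCc2ccccc2)cc1 | intermediate
5 | (2R)-7,8-bis(benzyloxy)-2-[4-(benzyloxy)phenyl]-2H-chromene-3-carbaldehyde | c1ccccc1COc1ccc([C@H]2Oc3c(ccc(OCc4ccccc4)c3OCc3ccccc3)C=C2C=O)cc1 | intermediate
6 | (2R)-7,8-bis(benzyloxy)-2-[4-(benzyloxy)phenyl]-2H-chromen-3-yl formate | c1ccccc1COc1ccc([C@H]2Oc3c(ccc(OCc4ccccc4)c3OCc3ccccc3)C=C2OC=O)cc1 | intermediate
7 | (2R)-7,8-bis(benzyloxy)-2-[4-(benzyloxy)phenyl]chroman-3-one | c1ccccc1COc1ccc([C@H]2Oc3c(ccc(OCc4ccccc4)c3OCc3ccccc3)CC2=O)cc1 | intermediate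
8 | (2R,3R)-7,8-bis(benzyloxy)-2-[4-(benzyloxy)phenyl]chroman-3-ol | c1ccccc1COc1ccc([C@H]2Oc3c(ccc(OCc4ccccc4)c3OCc3ccccc3)C[C@H]2O)cc1 | intermediate
9 | (2R,3R)-7,8-bis(benzyloxy)-2-[4-(benzyloxy)phenyl]-3-[(tert-butyldimethylsilyl)oxy]chroman | c1ccccc1COc1ccc([C@H]2Oc3c(ccc(OCc4ccccc4)c3OCc3ccccc3)C[C@H]2O[Si](C)(C)C(C)(C)C)cc1 | intermediate
10 | (2R,3R)-7,8-bis(benzyloxy)-2-[4-(benzyloxy)phenyl]-3-[(tert-butyldimethylsilyl)oxy]chroman-4-ol (C4 epimers) | c1ccccc1COc1ccc([C@H]2Oc3c(ccc(OCc4ccccc4)c3OCc3ccccc3)C(O)[C@H]2O[Si](C)(C)C(C)(C)C)cc1 | intermediate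
11 | (2R,3S)-7,8-bis(benzyloxy)-2-[4-(benzyloxy)phenyl]-3-[(tert-butyldimethylsilyl)oxy]chroman-4-one (2,3-cis) | c1ccccc1COc1ccc([C@H]2Oc3c(ccc(OCc4ccccc4)c3OCc3ccccc3)C(=O)[C@H]2O[Si](C)(C)C(C)(C)C)cc1 | intermediate
12 | (2R,3R,4R)-7,8-bis(benzyloxy)-2-[4-(benzyloxy)phenyl]-3-[(tert-butyldimethylsilyl)oxy]chroman-4-ol | c1ccccc1COc1ccc([C@H]2Oc3c(ccc(OCc4ccccc4)c3OCc3ccccc3)[C@@H](O)[C@H]2O[Si](C)(C)C(C)(C)C)cc1 | intermediate
13 | (2R,3R,4R)-7,8-bis(benzyloxy)-2-[4-(benzyloxy)phenyl]chroman-3,4-diol (tri-O-benzylteracacidin) | c1ccccc1COc1ccc([C@H]2Oc3c(ccc(OCc4ccccc4)c3OCc3ccccc3)[C@@H](O)[C@H]2O)cc1 | intermediate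
14 | tri-O-benzylteracacidin 3,4-carbonate (cis-fused) | c1ccccc1COc1ccc([C@H]2Oc3c(ccc(OCc4ccccc4)c3OCc3ccccc3)[C@@H](OC(=O)O5)[C@H]25)cc1 | intermediate
15 | 6-iodo-tri-O-benzylteracacidin 3,4-carbonate | c1ccccc1COc1ccc([C@H]2Oc3c(cc(I)c(OCc4ccccc4)c3OCc3ccccc3)[C@@H](OC(=O)O5)[C@H]25)cc1 | intermediate
16 | 6-(chloromagnesio)-tri-O-benzylteracacidin 3,4-carbonate (LiCl complex) | c1ccccc1COc1ccc([C@H]2Oc3c(cc([Mg]Cl)c(OCc4ccccc4)c3OCc3ccccc3)[C@@H](OC(=O)O5)[C@H]25)cc1 | intermediate
17 | sodium 2,3-bis(benzyloxy)-6-formylphenoxide | O=Cc1ccc(OCc2ccccc2)c(OCc2ccccc2)c1[O-].[Na+] | intermediate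
18 | 6-{[3,4-bis(benzyloxy)-2-hydroxyphenyl](hydroxy)methyl}-tri-O-benzylteracacidin 3,4-carbonate (carbinol epimers) | c1ccccc1COc1ccc([C@H]2Oc3c(cc(C(O)c4ccc(OCc5ccccc5)c(OCc5ccccc5)c4O)c(OCc4ccccc4)c3OCc3ccccc3)[C@@H](OC(=O)O6)[C@H]26)cc1 | intermediate
19 | 2-chloro-1-(3,4-dihydroxyphenyl)ethanone | O=C(CCl)c1ccc(O)c(O)c1 | starting material
20 | 2-(3,4-dihydroxyphenyl)-2-oxoethyl benzoate | O=C(COC(=O)c1ccccc1)c1ccc(O)c(O)c1 | intermediate
21 | 2-[3,4-bis(benzyloxy)phenyl]-2-oxoethyl benzoate | O=C(COC(=O)c1ccccc1)c1ccc(OCc2ccccc2)c(OCc2ccccc2)c1 | intermediate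
22 | (Z)-2-[3,4-bis(benzyloxy)phenyl]-2-(trimethylsilyloxy)ethenyl benzoate | C[Si](C)(C)O/C(=C\OC(=O)c1ccccc1)c1ccc(OCc2ccccc2)c(OCc2ccccc2)c1 | intermediate
23 | 6-{(E)-[4,5-bis(benzyloxy)-6-oxocyclohexa-2,4-dien-1-ylidene]methyl}-tri-O-benzylteracacidin 3,4-carbonate | c1ccccc1COc1ccc([C@H]2Oc3c(cc(/C=C4\C=CC(OCc5ccccc5)=C(OCc5ccccc5)C4=O)c(OCc4ccccc4)c3OCc3ccccc3)[C@@H](OC(=O)O6)[C@H]26)cc1 | intermediate
24 | 2-O-trimethylsilyl ketal of 25 (C2 epimers) | c1ccccc1COc1ccc([C@H]2Oc3c(cc([C@H]4c5ccc(OCc6ccccc6)c(OCc6ccccc6)c5OC(O[Si](C)(C)C)(c5ccc(OCc6ccccc6)c(OCc6ccccc6)c5)[C@@H]4OC(=O)c4ccccc4)c(OCc4ccccc4)c3OCc3ccccc3)[C@@H](OC(=O)O7)[C@H]27)cc1 | intermediate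
25 | 6-{(3,4-trans)-3-(benzoyloxy)-7,8-bis(benzyloxy)-2-[3,4-bis(benzyloxy)phenyl]-2-hydroxychroman-4-yl}-tri-O-benzylteracacidin 3,4-carbonate (C2 anomers) | c1ccccc1COc1ccc([C@H]2Oc3c(cc([C@H]4c5ccc(OCc6ccccc6)c(OCc6ccccc6)c5OC(O)(c5ccc(OCc6ccccc6)c(OCc6ccccc6)c5)[C@@H]4OC(=O)c4ccccc4)c(OCc4ccccc4)c3OCc3ccccc3)[C@@H](OC(=O)O7)[C@H]27)cc1 | intermediate
26 | 6-{(2,3-cis-3,4-trans)-3-(benzoyloxy)-7,8-bis(benzyloxy)-2-[3,4-bis(benzyloxy)phenyl]chroman-4-yl}-tri-O-benzylteracacidin 3,4-carbonate | c1ccccc1COc1ccc([C@H]2Oc3c(cc([C@H]4c5ccc(OCc6ccccc6)c(OCc6ccccc6)c5O[C@H](c5ccc(OCc6ccccc6)c(OCc6ccccc6)c5)[C@@H]4OC(=O)c4ccccc4)c(OCc4ccccc4)c3OCc3ccccc3)[C@@H](OC(=O)O7)[C@H]27)cc1 | intermediate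
27 | hepta-O-benzyl ether of the target (three secondary hydroxyls free) | c1ccccc1COc1ccc([C@H]2Oc3c(cc([C@H]4c5ccc(OCc6ccccc6)c(OCc6ccccc6)c5O[C@H](c5ccc(OCc6ccccc6)c(OCc6ccccc6)c5)[C@@H]4O)c(OCc4ccccc4)c3OCc3ccccc3)[C@@H](O)[C@H]2O)cc1 | intermediate
28 | CNP0174688.1 | Oc1ccc([C@H]2Oc3c(cc([C@H]4c5ccc(O)c(O)c5O[C@H](c5ccc(O)c(O)c5)[C@@H]4O)c(O)c3O)[C@@H](O)[C@H]2O)cc1 | target

## Step count and least certain steps

Total step count: 20. Longest linear sequence: 16 steps (steps 1, 3 to 13 and 17 to 20).

**Step 17 (key step, proposed new method).**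
- What may go wrong: poor facial discrimination at C4, because the highly stabilised cation may form only a loose ion pair and the silyl enol ether offers the phosphate no hydrogen bond; protodesilylation of 22 by the water released on ionisation; and incomplete 3,4-trans selectivity.
- Fallback (known chemistry), from 18 back to 25: purchased 1-[3,4-bis(benzyloxy)phenyl]ethanone F1 is converted through its oxime F2 (NH2OH·HCl, pyridine) by reductive acetylation (Fe, Ac2O, AcOH) into the enamide N-{1-[3,4-bis(benzyloxy)phenyl]ethenyl}acetamide F3. The known phosphoric acid-catalysed addition of such enamides to the ortho-quinone methide from 18 has an N–H hydrogen bond to the phosphate that tightens the transition state. It gives the 2-acetamidochroman F4, which loses acetamide with a trace of TsOH to give the 2,4-diaryl-4H-chromene F5. Dihydroxylation of the enol ether double bond of F5 (OsO4 cat., N-methylmorpholine N-oxide) on the face anti to the C4 aryl group gives the 2,3-dihydroxy hemiketal F6 with O3 trans to that group. Benzoylation of the secondary hydroxyl (BzCl, pyridine, −20 °C) rejoins the route at 25.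

**Step 18.**
- What may go wrong: hydride delivery to the wrong face of C2, because the C4 aryl group sits on the face anti to the benzoate where the silane must approach; ionisation and reduction at C4 of unit T; and acid cleavage of the interflavan bond.
- Fallback, from 25 back to 27: methanolysis (K2CO3, MeOH) gives the ester-free hemiketal tetraol F7, in equilibrium with its α-hydroxy ketone. Chelation-controlled reduction with Zn(BH4)2 gives the anti-1,2-diol F8. Mitsunobu cyclisation (PPh3, diisopropyl azodicarboxylate) of the phenol onto the benzylic C2 carbinol, with inversion, closes ring C as the 2,3-cis flavan and rejoins the route at 27 without any Lewis acid.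

**Step 13.**
- What may go wrong: slow exchange at the electron-rich iodide, competing attack on the carbonate, and dehydration and oligomerisation of the very easily ionised benzhydrol during work-up.
- Fallback, from 15 back to 18: Miyaura borylation of 15 (PdCl2(dppf), bis(pinacolato)diboron, KOAc, dioxane, 80 °C) gives the pinacol boronate F9. This is added to the free aldehyde 2 under [Rh(OH)(cod)]2 catalysis in aqueous dioxane, a neutral 1,2-addition that tolerates the phenol and the carbonate.

**Step 7.**
- What may go wrong: competing hydride abstraction at C2, which is benzylic to ring B and α to O1, and over-oxidation, both of which erode the yield.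
- Fallback, from 5 back to 13: RhCl(PPh3)3-mediated decarbonylation of 5 gives the flav-3-ene F10 (same spatial arrangement at C2; kept at the lowest workable temperature to avoid electrocyclic racemisation). Woodward cis-hydroxylation (I2, AgOAc, wet AcOH) places iodine anti to the C2 aryl group and, through the acetoxonium ion, both oxygens on the aryl face, giving the all-cis diol monoacetate F11 (4-acetate drawn). Methanolysis (K2CO3, MeOH) rejoins the route at 13.

**Step 20.**
- What may go wrong: reductive cleavage of the benzylic C4–O bond of unit T alongside the benzyl ethers.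
- Fallback, from 26 back to 28: the benzyl ethers are removed without hydrogen while both esters still deactivate their surroundings (BCl3, pentamethylbenzene, CH2Cl2, −78 °C), giving the heptaphenol benzoate carbonate F12. Methanolysis in degassed MeOH (K2CO3, argon) then gives 28.

## Further compounds

F1 | step 17 | 1-[3,4-bis(benzyloxy)phenyl]ethanone (purchased) | CC(=O)c1ccc(OCc2ccccc2)c(OCc2ccccc2)c1
F2 | step 17 | 1-[3,4-bis(benzyloxy)phenyl]ethanone oxime | CC(=NO)c1ccc(OCc2ccccc2)c(OCc2ccccc2)c1
F3 | step 17 | N-{1-[3,4-bis(benzyloxy)phenyl]ethenyl}acetamide | C=C(NC(C)=O)c1ccc(OCc2ccccc2)c(OCc2ccccc2)c1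
F4 | step 17 | 6-{2-acetamido-7,8-bis(benzyloxy)-2-[3,4-bis(benzyloxy)phenyl]chroman-4-yl}-tri-O-benzylteracacidin 3,4-carbonate (C2 epimers) | c1ccccc1COc1ccc([C@H]2Oc3c(cc([C@H]4c5ccc(OCc6ccccc6)c(OCc6ccccc6)c5OC(NC(C)=O)(c5ccc(OCc6ccccc6)c(OCc6ccccc6)c5)C4)c(OCc4ccccc4)c3OCc3ccccc3)[C@@H](OC(=O)O7)[C@H]27)cc1
F5 | step 17 | 6-{7,8-bis(benzyloxy)-2-[3,4-bis(benzyloxy)phenyl]-4H-chromen-4-yl}-tri-O-benzylteracacidin 3,4-carbonate | c1ccccc1COc1ccc([C@H]2Oc3c(cc([C@H]4c5ccc(OCc6ccccc6)c(OCc6ccccc6)c5OC(c5ccc(OCc6ccccc6)c(OCc6ccccc6)c5)=C4)c(OCc4ccccc4)c3OCc3ccccc3)[C@@H](OC(=O)O7)[C@H]27)cc1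
F6 | step 17 | 6-{(3,4-trans)-7,8-bis(benzyloxy)-2-[3,4-bis(benzyloxy)phenyl]-2,3-dihydroxychroman-4-yl}-tri-O-benzylteracacidin 3,4-carbonate (C2 anomers) | c1ccccc1COc1ccc([C@H]2Oc3c(cc([C@H]4c5ccc(OCc6ccccc6)c(OCc6ccccc6)c5OC(O)(c5ccc(OCc6ccccc6)c(OCc6ccccc6)c5)[C@@H]4O)c(OCc4ccccc4)c3OCc3ccccc3)[C@@H](OC(=O)O7)[C@H]27)cc1
F7 | step 18 | 6-{(3,4-trans)-7,8-bis(benzyloxy)-2-[3,4-bis(benzyloxy)phenyl]-2,3-dihydroxychroman-4-yl}-tri-O-benzylteracacidin (C2 anomers) | c1ccccc1COc1ccc([C@H]2Oc3c(cc([C@H]4c5ccc(OCc6ccccc6)c(OCc6ccccc6)c5OC(O)(c5ccc(OCc6ccccc6)c(OCc6ccccc6)c5)[C@@H]4O)c(OCc4ccccc4)c3OCc3ccccc3)[C@@H](O)[C@H]2O)cc1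
F8 | step 18 | 6-{1-[3,4-bis(benzyloxy)-2-hydroxyphenyl]-3-[3,4-bis(benzyloxy)phenyl]-2,3-dihydroxypropyl}-tri-O-benzylteracacidin (2,3-anti diol) | c1ccccc1COc1ccc([C@H]2Oc3c(cc([C@@H](c4ccc(OCc5ccccc5)c(OCc5ccccc5)c4O)[C@@H](O)[C@@H](O)c4ccc(OCc5ccccc5)c(OCc5ccccc5)c4)c(OCc4ccccc4)c3OCc3ccccc3)[C@@H](O)[C@H]2O)cc1
F9 | step 13 | 6-(4,4,5,5-tetramethyl-1,3,2-dioxaborolan-2-yl)-tri-O-benzylteracacidin 3,4-carbonate | c1ccccc1COc1ccc([C@H]2Oc3c(cc(B4OC(C)(C)C(C)(C)O4)c(OCc4ccccc4)c3OCc3ccccc3)[C@@H](OC(=O)O5)[C@H]25)cc1
F10 | step 7 | (2S)-7,8-bis(benzyloxy)-2-[4-(benzyloxy)phenyl]-2H-chromene | c1ccccc1COc1ccc([C@H]2Oc3c(ccc(OCc4ccccc4)c3OCc3ccccc3)C=C2)cc1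
F11 | step 7 | tri-O-benzylteracacidin 4-acetate (all-cis) | c1ccccc1COc1ccc([C@H]2Oc3c(ccc(OCc4ccccc4)c3OCc3ccccc3)[C@@H](OC(C)=O)[C@H]2O)cc1
F12 | step 20 | 3-O-benzoate (unit M) 3,4-carbonate (unit T) of the target | Oc1ccc([C@H]2Oc3c(cc([C@H]4c5ccc(O)c(O)c5O[C@H](c5ccc(O)c(O)c5)[C@@H]4OC(=O)c4ccccc4)c(O)c3O)[C@@H](OC(=O)O6)[C@H]26)cc1
A1 | alternative 1 | (R)-configured 1-[2,3-bis(benzyloxy)-4-hydroxyphenyl]-1-[3,4-bis(benzyloxy)-2-hydroxyphenyl]-3-[3,4-bis(benzyloxy)phenyl]prop-2-yne type diarylpropyne | Oc1ccc([C@H](C#Cc2ccc(OCc3ccccc3)c(OCc3ccccc3)c2)c2ccc(OCc3ccccc3)c(OCc3ccccc3)c2O)c(OCc2ccccc2)c1OCc1ccccc1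
A2 | alternative 2 | nona-O-benzyl target with the C4 hydroxyl of unit T as tert-butyldimethylsilyl ether | O(Cc7ccccc7)c1ccc([C@H]2Oc3c(cc([C@H]4c5ccc(OCc6ccccc6)c(OCc6ccccc6)c5O[C@H](c5ccc(OCc6ccccc6)c(OCc6ccccc6)c5)[C@@H]4OCc4ccccc4)c(OCc4ccccc4)c3OCc3ccccc3)[C@@H](O[Si](C)(C)C(C)(C)C)[C@H]2OCc2ccccc2)cc1
A3 | alternative 3 | 4-[2,3-bis(benzyloxy)-4-(pivaloyloxy)phenyl]-7,8-bis(benzyloxy)-3,4-dihydrocoumarin | CC(C)(C)C(=O)Oc1ccc([C@@H]4CC(=O)Oc5c4ccc(OCc6ccccc6)c5OCc5ccccc5)c(OCc2ccccc2)c1OCc1ccccc1
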